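The easy step comes first: substrate meets reagent, and I want to know how much substrate has reacted at the end of each flask.

| flask | substrate | reagent | time |
|---|---|---|---|
| delta | 1.2 M | 0.840 M | 80 s |
| beta | 1.2 M | 1.30 M | 80 s |
| alpha | 1.2 M | 1.90 M | 80 s |

    substrate + reagent ⇌ intermediate (K1 = 2.0 M⁻¹, k1 = 0.0086 M⁻¹ s⁻¹)
    intermediate ⇌ product + by-product (K2 = 2.2 M, k2 = 0.40 s⁻¹)
    reagent + by-product ⇌ idle adduct, settled at all times (K3 = 250 M⁻¹)

- part of the substrate that has reacted at the end, delta
- part of the substrate that has reacted at the end, beta
- part of the substrate that has reacted at the end, alpha
- what raising the concentration of reagent from its lowest to its highest value here does to the part of the substrate that has reacted (changes below 5 percentage points count as none) (it falls / no change / it rises)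

- for by-product the idle adduct is counted in
- run time (delta): 80 s

I go down the time scales, starting with the fastest. The catch of by-product is kept at balance at every moment, and at the start of delta the reagent holds idle adduct over free by-product at 210 to one, so while reagent lasts each by-product costs one more reagent. Next comes the intermediate: its half-life by the second step is 1.7 s, far shorter than the 96 s of substrate by the first step in delta, so intermediate stays low and the first step is the rate-limiting step. On the slowest rung, then, each substrate that reacts takes two reagent.

That leaves one rate to integrate: the first rate constant times substrate times reagent. In this count reagent falls by two for each substrate; two substrate minus reagent then keeps its charged value, and the logarithm of substrate over reagent grows steadily. The time in which that ratio grows by a factor e I call the ratio clock, 74.5 s in delta, the inverse of the rate constant times that fixed surplus. In beta it is 106 s, and in alpha 233 s. Starting from the charged ratio, I reckon 26.2% reacted in delta, 38.6% in beta and 52.5% in alpha, so my answer on the trend is: it rises. Delta carries less reagent than two per substrate, which makes reagent the limiting reagent, and my two-for-one count stops at 35.0% there.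

The forecast gives 26.5%, 38.8% and 52.8%, and on the trend: it rises. Its ground is the same count, “Each substrate consumed therefore uses two reagents”, and its delta figure stands slightly above mine.

The simulation gives 26.4%, 38.8% and 52.7%, and on the trend: it rises, by 26 percentage points.

At 80 s delta is not at rest, and 26% of its reagent is still free. The ratio clock says what comes next: read at 3.0 min, delta should stand at 32.9%, and the reading there is 33.5%, with 7.7% of its reagent free. Left ten times as long, to 800 s, delta has reacted 38.8% of its substrate, past the two-for-one count, with free by-product at 0.0894 M and 1.91% of its reagent still free.

(The rate constants stand for no real mixture; the rest is arithmetic.)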